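At early times neither flask holds a living end, so I start from how chains get begun.

    free monomer + initiator → living end + monomer in chains (k1 = 16 M⁻¹ s⁻¹)
    free monomer + living end → monomer in chains + living end, rate k2*[living end]*[free monomer] (k2 = 14000 M⁻¹ s⁻¹)
    initiator → spent initiator (k3 = 4.3 × 10⁻⁵ s⁻¹)
    protic impurity + free monomer → quenched substrate (k4 = 1100 M⁻¹ s⁻¹)
- epsilon: free monomer 0.0010 M; protic impurity 0.0500 mM; initiator 2.2 µM; time 5.0 min
- eta: free monomer 0.0010 M; protic impurity 0.0500 mM; initiator 2.2 µM; time 1.2 min
1. which of the two ends with the longer chains by the average number of monomer units in a chain (chains begun, living or dead) ("neither" if they lie within 10%) (epsilon / eta / neither)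
2. average number of monomer units in a chain (chains begun, living or dead) at the end, epsilon
3. average number of monomer units in a chain (chains begun, living or dead) at the end, eta
- the average divides the monomer in chains by the number of chains begun, living and dead together
- run time (epsilon): 5.0 min

The protic impurity acts first in both flasks: its half-life of 0.63 s is far shorter than either run, and it removes 0.0500 mM of free monomer, leaving 9.50 × 10⁻⁴ M. The initiator's own decay, with a half-life of 4.5 h, is far slower than the longer run, so I drop it. Growth of monomer in chains needs [living end], which begins at zero, so the curve starts by bending upward. Freezing [initiator] and [free monomer] at their starting values, [living end] climbs in a straight line at 3.34 × 10⁻⁸ M s⁻¹. The logarithm of [free monomer] then falls by half the squared ratio of time to a clock of 46.2 s. That puts the knee at 54.4 s, where [free monomer] has halved. Eta stops at 1.2 min with 6.68 × 10⁻⁴ M taken. Epsilon runs 6.49 clocks, so I count 9.50 × 10⁻⁴ M as taken.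

Given the monomer taken, the length needs no clock. Dividing the growth rate by the rate of beginning cancels [free monomer] and leaves [living end]/[initiator] times G = 875, the start ratio: units added per chain begun when [living end] equals [initiator]. With x the share of initiator begun, monomer taken = G × 2.2 µM × (−x − ln(1 − x)). By hand, x ≈ s/(1 + s/3), where s is the square root of twice the monomer taken over G times the initiator charge. For epsilon, s = 0.993 and x = 0.746, so free monomer is the limiting reagent and the length is 579. For eta, s = 0.833 and x = 0.652, giving 466. I pick epsilon.

The forecast also says epsilon, with 620 for epsilon, above mine, and 418 for eta, below mine, holding that “initiation stalls once the monomer runs out”.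

The simulation gives epsilon, with 620 for epsilon and 418 for eta. Eta left ten times as long reads 622 at 12.0 min, close to the length of epsilon. Putting eta's 52.1% of monomer in chains at 1.20 min through G = 875 gives s = 0.736 and a length of 401.

Take eta with 8.8 × 10⁻⁶ M of initiator, read at the same time. The clock shortens to 23.1 s, so I reckon 9.43 × 10⁻⁴ M taken, s = 0.495, and the start ratio gives a length of 252. The simulated flask gives 247, with 87.9% in chains.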